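The numbers in the tables are calculated on assumed constants; the scatter is artificial.

Don't read a slow, straight rise of monomer in chains as long chains: the readings show how much monomer has gone in, not how many chains share it.

the same everywhere: free monomer 0.055 M; pre-initiator 10 mol%

|  | transfer agent | remark | time |
|---|---|---|---|
| dawn | 0.023 M | run made earlier |  |
| autumn | 0.036 M | run made earlier |  |
| flask | 0.0165 M |  | 5.0 d |

| run | time / d | monomer in chains / % | free monomer / % |
|---|---|---|---|
| dawn | 0.333 | 1.3 | 100.6 |
| dawn | 0.833 | 1.9 | 99.1 |
| dawn | 1.67 | 2.3 | 98.6 |
| dawn | 2.50 | 4.1 | 97.4 |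
| dawn | 4.00 | 6.3 | 94.1 |
| dawn | 5.00 | 8.2 | 92.1 |
| dawn | 6.00 | 8.1 | 90.7 |
| autumn | 0.333 | 1.9 | 100.7 |
| autumn | 0.833 | 2.1 | 99.4 |
| autumn | 1.67 | 1.2 | 96.7 |
| autumn | 2.50 | 4.6 | 97.6 |
| autumn | 4.00 | 5.2 | 94.3 |
| autumn | 5.00 | 7.3 | 94.1 |
| autumn | 6.00 | 7.5 | 93.5 |

(scatter of a reading: 1 percentage point)

* whether the average number of monomer units in a chain (chains begun, living or dead) reaches 10 by 5.0 d (yes / no)
* average number of monomer units in a chain (chains begun, living or dead) at 5.0 d

- the average divides the monomer in chains by the number of chains begun, living and dead together
- the earlier runs do not show the number of chains; that part of a forecast is a guess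

So fold what you can see into one number: monomer in chains at the asked time divided by the pre-initiator charged, the units per pre-initiator charged. The dawn run reads 0.820 at 5.00 d. The autumn run reads 0.730, but its monomer in chains differs from the dawn run's by only 0.9 percentage points, with a scatter of 1 point. So I carry the dawn value, as a reading, to the flask, whose transfer agent lies closer to the dawn run's than to the autumn run's.

If each pre-initiator spent begins one chain, the average length, or degree of polymerisation, is this number divided by the share of pre-initiator spent. Reaching 10 then needs a spent share below 8.20%.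

One number isn't enough: the earlier runs do not show the number of chains, so that share has to be guessed. My own guess is no: if 0.5 of the pre-initiator is spent, the average comes to about 1.64.

The forecast said no and 2, within 1 to 6, a higher average than my 1.64: “Reaching 10 looks unlikely.” The flask gives no and 2.50.

    pre-initiator → initiator (k = 5.20 × 10⁻⁵ min⁻¹)
    living end → dead end (k = 0.00490 min⁻¹)
    free monomer + initiator → living end + monomer in chains (k = 0.180 L mol⁻¹ min⁻¹)
    free monomer + living end → monomer in chains + living end, rate k4*[living end]*[free monomer] (k = 0.170 L mol⁻¹ min⁻¹)
    living end + transfer agent → dead chain (kL = 0.0580 L mol⁻¹ min⁻¹)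

At 5.00 d the flask has 69% of its pre-initiator left, so 31.0% is spent, and the dawn reading 0.820 over that share gives 2.65, against the flask's 2.50. The neighbour with 0.041 M of transfer agent has 6.85% of its charged free monomer in chains and 69% of its pre-initiator left. Its own number, 0.685, over its spent share gives 2.19, and its average stands at 2.22.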